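Read the substrate column of the two earlier runs first, because ash and birch are asked about the same substrate at other temperatures.

| flask | substrate | first nucleophile | second nucleophile | temperature | remark | time |
|---|---|---|---|---|---|---|
| north-west | 0.0050 M | 6 mM | 0.011 M | 57 °C | run made earlier |  |
| south-east | 0.020 M | 6 mM | 0.011 M | 72 °C | run made earlier |  |
| ash | 0.010 M | 6.00 mM | 0.0110 M | 60 °C |  | 8.0 h |
| birch | 0.010 M | 6.00 mM | 0.0110 M | 68 °C |  | 8.0 h |

| run | time / h | other capture product / % | target / % | intermediate / % | substrate / % |
|---|---|---|---|---|---|
| north-west | 0.417 | 3 | 0 | 1 | 98 |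
| north-west | 1.33 | 7 | 0 | 4 | 97 |
| north-west | 2.50 | 11 | 0 | 0 | 88 |
| north-west | 3.00 | 13 | 0 | 1 | 84 |
| north-west | 5.00 | 22 | 2 | 0 | 80 |
| north-west | 6.00 | 26 | 1 | 3 | 77 |
| north-west | 8.00 | 30 | 0 | 0 | 70 |
| south-east | 0.500 | 15 | 0 | 1 | 88 |
| south-east | 1.33 | 32 | 1 | 1 | 69 |
| south-east | 1.50 | 35 | 0 | 0 | 68 |
| south-east | 3.00 | 56 | 2 | 2 | 43 |
| south-east | 4.00 | 53 | 7 | 4 | 34 |

(readings scatter by 1.5 percentage points)

* which of these there is most of at the end, counted by the substrate in it, ash (intermediate / substrate / target / other capture product)
* which of these there is most of at the end, counted by the substrate in it, birch (intermediate / substrate / target / other capture product)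
* amount of the one of these that there is most of at the end, in percent of the substrate charged, ash
* amount of the one of these that there is most of at the end, in percent of the substrate charged, birch

- the numbers in the tables scatter with a standard deviation of 1.5 percentage points

Let S be the fraction of the charged substrate left. The north-west run gives S = 70% at 8.00 h, so a first-order loss S = exp(−kt) has 0.0446 h⁻¹. The south-east run gives 0.281 h⁻¹ from its 3.00 h reading and 0.270 h⁻¹ from its 4.00 h reading, a steady loss although the other capture product reads 56% and then 53%.

Ash lasts as long as that north-west reading and runs hotter, so its S lies below 70%. It runs cooler than the south-east run, so its S lies above 11.6%. To tighten this we take ln k as straight in temperature, which puts ash a fraction 0.200 of the way between the runs. The quantity we carry is k, the first-order loss constant of the substrate, the fall of ln S per hour; for ash it is 0.0639 h⁻¹. That gives S = 60.0%. Moving the north-west reading by one scatter either way narrows the bracket to 58.5% to 61.5%.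

Now we put the answer back in. Ash loses 4.00 mM of substrate, and birch, with 0.167 h⁻¹ and S = 26.3%, loses 7.37 mM. Both stay below the 0.0110 M of second nucleophile. The south-east run read 7% target once its loss of 13.2 mM had passed that charge. So we book the loss to the other capture product, 73.7% in birch.

The forecast gives substrate at 58% in ash, just under our bracket, and other capture product at 72% in birch, holding that “Target appears only once that nucleophile runs out”.

The flask gives substrate at 59.5% in ash, inside the bracket, and other capture product at 75.0% in birch.

    substrate → intermediate (k = 0.0650 h⁻¹, Ea = 116 kJ mol⁻¹)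
    first nucleophile + intermediate ⇌ target (K = 480 M⁻¹, k = 38000 M⁻¹ h⁻¹, Ea = 41.0 kJ mol⁻¹, ΔH = 31.0 kJ mol⁻¹)
    second nucleophile + intermediate → other capture product (k = 3.40 × 10⁵ M⁻¹ h⁻¹, Ea = 47.0 kJ mol⁻¹)
    (constants at 60 °C)

Time turns the answer for ash. Its S falls to 0.5 at ln(2)/k = 10.8 h, and in the simulated flask substrate and other capture product stand equal at 10.7 h. For ash left until 30 h, the same k gives S = 14.7%. That neighbouring flask holds 14.2% substrate and 85.8% other capture product, with 22% of the second nucleophile's own charge left.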